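If Kj and Ju react by two routes, each first order in both, then the ratio of the two rates contains neither, and from this the forecast's author and I draw different views of the set-ups.

all flasks: Dw 4.00 mM; Xo 1.0 mM
- red: Kj 0.020 M; Ju 0.0160 M; one stirred flow tank at steady state, fed with the mixture as stated, mean residence time 4.0 d
- amber: Kj 0.020 M; Ju 0.0160 M; everything together in a closed stirred flask, run for 4.0 d; time 4.0 d
- teal: Kj 0.020 M (fed, over 3.20 d); Ju 0.0160 M; all but Kj at the start; Kj goes in evenly over 3.20 d, the run ends at 4.0 d; time 4.0 d
- green: Kj 0.020 M; Ju 0.0160 M (fed, over 3.20 d); all but Ju at the start; Ju goes in evenly over 3.20 d, the run ends at 4.0 d; time 4.0 d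

* the set-up with the highest share of Dz in all that became Dz or Kj.Dz or Kj.Ju, at the outlet or at the end ("none" if the first two lie within 2 percentage points) (red / amber / teal / green / none)
* share of Dz in all that became Dz or Kj.Dz or Kj.Ju, at the outlet or at the end, red
* share of Dz in all that became Dz or Kj.Dz or Kj.Ju, at the outlet or at the end, amber
* share of Dz in all that became Dz or Kj.Dz or Kj.Ju, at the outlet or at the end, teal
* share of Dz in all that became Dz or Kj.Dz or Kj.Ju, at the outlet or at the end, green

- percentages count the Kj that a species holds: one Kj.Dz counts as two
- the stated concentrations are those of everything mixed, before any reaction; amounts are the same in each set-up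
- the feed brings no volume worth counting
- the share counts what is present at the end, not what went on to other products
- run time (amber): 4.0 d

I write the catalysed route, which gives Dz, over the plain route, which gives Kj.Ju. Kj and Ju cancel, and free Xo times 49.1 /M²/min over 0.0190 /M/min is 2.58; this split, the selectivity factor of the pair, is what I carry.

The free Xo is a curve, and I replace it by its mean, taken as the charge. That seems safe: with Dz taken at the whole Kj charge as an upper mark, the Xo + Dz route alone gives free Xo a half-life of 21.9 d, longer than the 4.0 d of the run.

So every fraction of the charge that passes these routes divides in the same proportion, however it is dosed. My view is that the four set-ups differ little and all lie near one ceiling, for amber a share below 72.1 %. Any Dz lost afterwards only lowers the share, and my reckoning goes no further.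

The other side answers that Dz does not stay. With Kj as charged, the Kj + Dz route alone gives Dz a half-life of 2.5 d, shorter than the run, and each Kj.Dz counts twice against the share.

The forecast therefore spreads the set-ups: 43 % for red, 47.5 % for amber, 55 % for teal and 47 % for green, with teal best, on the ground that “trickling in Kj (teal) keeps that loss lowest”.

The simulation gives 43.1 % for red, 47.2 % for amber, 53.7 % for teal and 47.6 % for green, so teal is best, as the forecast said.

    Kj + Ju + Xo → Xo + Dz (k1 = 49.1 /M²/min)
    Dw + Ju + Xo → Xo + Yx (k2 = 8.28 /M²/min)
    Kj + Dz → Kj.Dz (k3 = 0.00977 /M/min)
    Kj + Ju → Kj.Ju (k4 = 0.0190 /M/min)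
    Xo + Dz → Xo.Dz (k5 = 0.00110 /M/min)

Amber at 4.00 d still keeps the split: with free Xo at 95.6 %, 2.58 times its Kj.Ju of 20.1 % gives 51.9 % of the Kj as Dz made, and Dz, the Dz inside Kj.Dz and Xo.Dz together hold 51.8 %. The largest single effect on the gap is Kj + Dz: without it, teal's lead over red falls from 11 percentage points to 0.93 points. My view fits better early: amber at 25 h shows 60.4 %. The neighbour of amber with 0.0040 M of Xo has split 10.3; on its Kj.Ju of 6.69 % that makes 69.2 %, its forms hold 68.9 %, and its share is 62.9 %.

The constants used here were chosen freely.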